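**Retrosynthetic overview**
- The target's only stereocentre comes last: asymmetric transfer hydrogenation of the macrocyclic aryl benzyl ketone.
- The 18-membered ring (the only ring that is formed) is closed at the ring A–O–ring B diaryl ether. A boron-masked pyrogallol oxygen displaces fluoride para to the ketone (intramolecular SNAr).
- The open-chain tetraphenol comes from global demethylation of its tetramethyl ether. The ring A–CH2CH2–ring D link is made by hydroboration/B-alkyl Suzuki coupling of 3,4,5-trimethoxystyrene with a ring D aryl bromide.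
- The ring B–C(=O)–CH2–ring C unit comes from a ring C aldehyde (via its tosylhydrazone) and 4-fluorobenzaldehyde. The ring D–O–ring C ether comes from SNAr of 3-bromophenol on 2-fluoro-3-methoxybenzaldehyde.
- All four benzene rings are bought. Bond order: D–O–C, then C–CH2–CO–B, then A–CH2CH2–D, then A–O–B (macrocycle), then C=O to (S)-CHOH.

Notation: ring A = trioxygenated ring; ring B = para-phenylene on the carbinol carbon; ring C = hydroxylated 1,2,3-trisubstituted ring; ring D = meta-phenylene. The stereocentre in the given SMILES reads as (S).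

**Route**

Step 1
Reactants: 1 3-bromophenol; 2 2-fluoro-3-methoxybenzaldehyde
Product: 3 2-(3-bromophenoxy)-3-methoxybenzaldehyde
Conditions: K2CO3 (1.5 equiv), DMAc, 110 °C
Reagents that add atoms: none
Why: SNAr (addition–elimination): the ortho-formyl group activates the C–F bond toward the phenoxide and the aryl bromide is inert, which gives the ring D–O–ring C ether.

Step 2
Reactants: 3 2-(3-bromophenoxy)-3-methoxybenzaldehyde; 4 4-methylbenzenesulfonohydrazide; 5 4-fluorobenzaldehyde
Product: 8 2-[2-(3-bromophenoxy)-3-methoxyphenyl]-1-(4-fluorophenyl)ethan-1-one, via tosylhydrazone 6 (not isolated), via aryldiazomethane 7 (not isolated)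
Conditions: 4 (1.0 equiv), MeOH, 60 °C, evaporate; then 5 (0.8 equiv), K2CO3 (2 equiv), 1,4-dioxane, 110 °C
Reagents that add atoms: none
Why: Bamford–Stevens generation of the aryldiazomethane, then Büchner–Curtius–Schlotterbeck-type addition to the aldehyde with 1,2-hydride shift and loss of N2 (formal formyl C–H insertion), places the carbonyl on the fluorophenyl side.

Step 3
Reactants: 9 3,4,5-trimethoxybenzaldehyde
Product: 10 5-ethenyl-1,2,3-trimethoxybenzene
Conditions: Ph3PCH3Br (1.3 equiv), KOtBu (1.3 equiv), THF, 0 °C to rt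
Reagents that add atoms: methyltriphenylphosphonium bromide, C[P+](c1ccccc1)(c1ccccc1)c1ccccc1.[Br-]
Why: Wittig methylenation of a non-enolisable aromatic aldehyde.

Step 4
Reactants: 10 5-ethenyl-1,2,3-trimethoxybenzene; 11 9-borabicyclo[3.3.1]nonane; 8 2-[2-(3-bromophenoxy)-3-methoxyphenyl]-1-(4-fluorophenyl)ethan-1-one
Product: 13 1-(4-fluorophenyl)-2-(3-methoxy-2-{3-[2-(3,4,5-trimethoxyphenyl)ethyl]phenoxy}phenyl)ethan-1-one, via alkylborane 12 (not isolated)
Conditions: 10 (1.3 equiv), 11 (1.25 equiv), THF, 0 °C to rt; then 8, Pd(dppf)Cl2 (5 mol%), 3 M aq K3PO4, THF/DMF, 60 °C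
Reagents that add atoms: none
Why: Anti-Markovnikov hydroboration of the styrene, then B-alkyl Suzuki–Miyaura coupling of the primary alkylborane with the aryl bromide; the weak aqueous base leaves the enolisable fluoroaryl ketone alone.

Step 5
Reactants: 13 1-(4-fluorophenyl)-2-(3-methoxy-2-{3-[2-(3,4,5-trimethoxyphenyl)ethyl]phenoxy}phenyl)ethan-1-one
Product: 14 1-(4-fluorophenyl)-2-(3-hydroxy-2-{3-[2-(3,4,5-trihydroxyphenyl)ethyl]phenoxy}phenyl)ethan-1-one
Conditions: BBr3 (8 equiv), CH2Cl2, −78 °C to rt; then H2O, 0 °C; crude product kept under argon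
Reagents that add atoms: none
Why: Lewis-acid cleavage of all four aryl methyl ethers (O–B complexation, bromide attack at methyl); the diaryl ether, aryl fluoride and deoxybenzoin ketone survive, as is routine for methoxylated deoxybenzoins.

Step 6
Reactants: 14 1-(4-fluorophenyl)-2-(3-hydroxy-2-{3-[2-(3,4,5-trihydroxyphenyl)ethyl]phenoxy}phenyl)ethan-1-one; 15 phenylboronic acid
Product: 18 macrocyclic triphenol ketone, via seco phenylboronate 16 (not isolated), via macrocyclic phenylboronate 17 (not isolated)
Conditions: 15 (1.2 equiv), 4 Å MS, THF, rt, evaporate; then Cs2CO3 (3.5 equiv), degassed DMSO (2 mM), 90 °C; then H2O (pH 5)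
Reagents that add atoms: none
Why: Proposed new method: boron-masked pyrogallol SNAr macro-etherification – PhB(OH)2 esterifies two adjacent ring A oxygens (necessarily including the central one), so the single free phenoxide is an outer oxygen (the two outer oxygens are symmetry-equivalent) and it adds para to the ring B ketone (Meisenheimer intermediate, loss of fluoride) to close the 18-membered ring at high dilution, while the boron also stops Smiles migration of the acyl-activated ring B onto the central oxygen; the closest known reactions are the borate-directed outer-O-alkylation of gallates and nitro- or carbonyl-activated SNAr diaryl ether macrocyclisations.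

Step 7
Reactants: 18 macrocyclic triphenol ketone
Product: 19 target CNP0356934.1 [(S)-carbinol of 18]
Conditions: RuCl(p-cymene)[(S,S)-TsDPEN] (5 mol%), HCO2H/Et3N (5:2), DMF, 40 °C
Reagents that add atoms: none
Why: Noyori–Ikariya asymmetric transfer hydrogenation: the (S,S)-catalyst delivers hydride to the Re face of the aryl benzyl ketone (ring B as the aryl group in the CH/π contact) and sets the (S)-carbinol, as for (S)-1-arylalkanols; the acidic formate medium keeps the phenols protonated.

**Compound list**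

1 | 3-bromophenol | Oc1cccc(Br)c1 | starting material
2 | 2-fluoro-3-methoxybenzaldehyde | COc1cccc(C=O)c1F | starting material
3 | 2-(3-bromophenoxy)-3-methoxybenzaldehyde | COc1cccc(C=O)c1Oc1cccc(Br)c1 | intermediate
4 | 4-methylbenzenesulfonohydrazide (TsNHNH2) | Cc1ccc(cc1)S(=O)(=O)NN | starting material
5 | 4-fluorobenzaldehyde | O=Cc1ccc(F)cc1 | starting material
6 | (E)-N'-{[2-(3-bromophenoxy)-3-methoxyphenyl]methylidene}-4-methylbenzenesulfonohydrazide (tosylhydrazone of 3) | COc1cccc(/C=N/NS(=O)(=O)c2ccc(C)cc2)c1Oc1cccc(Br)c1 | intermediate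
7 | 2-(3-bromophenoxy)-1-(diazomethyl)-3-methoxybenzene | COc1cccc(C=[N+]=[N-])c1Oc1cccc(Br)c1 | intermediate
8 | 2-[2-(3-bromophenoxy)-3-methoxyphenyl]-1-(4-fluorophenyl)ethan-1-one | COc1cccc(CC(=O)c2ccc(F)cc2)c1Oc1cccc(Br)c1 | intermediate
9 | 3,4,5-trimethoxybenzaldehyde | COc1cc(C=O)cc(OC)c1OC | starting material
10 | 5-ethenyl-1,2,3-trimethoxybenzene (3,4,5-trimethoxystyrene) | COc1cc(C=C)cc(OC)c1OC | intermediate
11 | 9-borabicyclo[3.3.1]nonane (9-BBN) | B1C2CCCC1CCC2 | starting material
12 | 9-[2-(3,4,5-trimethoxyphenyl)ethyl]-9-borabicyclo[3.3.1]nonane | COc1cc(CCB2C3CCCC2CCC3)cc(OC)c1OC | intermediate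
13 | 1-(4-fluorophenyl)-2-(3-methoxy-2-{3-[2-(3,4,5-trimethoxyphenyl)ethyl]phenoxy}phenyl)ethan-1-one (open-chain tetramethyl ether) | COc1cc(CCc2cccc(Oc3c(OC)cccc3CC(=O)c3ccc(F)cc3)c2)cc(OC)c1OC | intermediate
14 | 1-(4-fluorophenyl)-2-(3-hydroxy-2-{3-[2-(3,4,5-trihydroxyphenyl)ethyl]phenoxy}phenyl)ethan-1-one (open-chain tetraphenol) | Oc1cc(CCc2cccc(Oc3c(O)cccc3CC(=O)c3ccc(F)cc3)c2)cc(O)c1O | intermediate
15 | phenylboronic acid | OB(O)c1ccccc1 | starting material
16 | ring A O,O-phenylboronate of 14 (2-phenyl-1,3,2-benzodioxaborole across the central and one outer oxygen; the other outer OH free) | Oc1cc(CCc2cccc(Oc3c(O)cccc3CC(=O)c3ccc(F)cc3)c2)cc2OB(c3ccccc3)Oc12 | intermediate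
17 | ring A O,O-phenylboronate of 18 (boron on the two ring A oxygens that end as free OH; third ring A oxygen bonded to ring B) | O1c2cc3cc(c2OB1c1ccccc1)Oc1ccc(cc1)C(=O)Cc1cccc(O)c1Oc1cccc(c1)CC3 | intermediate
18 | macrocyclic triphenol ketone: 18-membered ring, ring A (1,2-dihydroxy; C3–O to ring B; C5–CH2CH2 to ring D), ring B (1,4-phenylene carrying C(=O)CH2 to ring C C1), ring C (3-hydroxy; C2–O to ring D), ring D (1,3-phenylene) | Oc1cc2cc(c1O)Oc1ccc(cc1)C(=O)Cc1cccc(O)c1Oc1cccc(c1)CC2 | intermediate
19 | target CNP0356934.1: 18 with the ketone reduced to the (S)-configured CH(OH) on the carbon attached to ring B | Oc1cc2cc(c1O)Oc1ccc(cc1)[C@@H](O)Cc1cccc(O)c1Oc1cccc(c1)CC2 | target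

**Totals**

Total steps: 7. Longest linear sequence: 6 (steps 1, 2, 4, 5, 6, 7; step 3 is the side branch).

**Steps most likely to fail, with fallbacks**

Step 6 (the proposed new step). The boron mask on a pyrogallol is precedented only for O-alkylation in water. It may not hold under Cs2CO3 and fluoride in DMSO at 90 °C. If it is lost, arylation at the central oxygen, Smiles isomerisation, pyrogallol autoxidation and oligomers are expected. The fallback uses only known chemistry: the regiochemistry is fixed by methyl ethers in the starting material and the deprotection follows ring closure. It sets out from 8. Commercial 3-hydroxy-4,5-dimethoxybenzaldehyde F1 is methylenated (Ph3PCH3Br, KOtBu 2.3 equiv, THF) to 5-ethenyl-2,3-dimethoxyphenol F2. Compound 11 (2.2 equiv, THF) converts F2 into the O,C-diborylated alkylborane F3, which is coupled with 8 (Pd(dppf)Cl2, aq K3PO4, THF/DMF, 60 °C) to the monophenol seco ketone F4. Conventional carbonate-mediated SNAr macro-etherification (Cs2CO3, DMSO, 2 mM, 90 °C) gives the macrocyclic trimethyl ether ketone F5. BBr3 (CH2Cl2, −78 °C to rt) then removes the three methyl groups, and the fallback comes back to the route at 18.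

Step 7. The free catechol and phenol may bind the ruthenium catalyst, and the electron-rich macrocyclic ketone may reduce slowly or with eroded ee. The fallback sets out from 18. Silylation (TBSCl, imidazole, DMF) gives the tris(tert-butyldimethylsilyl) ether F6. Corey–Bakshi–Shibata reduction with (R)-2-methyl-CBS-oxazaborolidine (20 mol%) and BH3·SMe2 in THF at −20 °C gives the silylated (S)-alcohol F7. TBAF buffered with AcOH (THF, 0 °C) removes the silyl groups, and the fallback comes back at 19.

Step 2. The diazo/aldehyde union can divert to aryl migration, azine formation or condensation of the product ketone with the aldehyde. The fallback sets out from 3. Horner–Wittig condensation of 3 with diphenyl [anilino(4-fluorophenyl)methyl]phosphonate F8 (made from 5, aniline and diphenyl phosphite) using Cs2CO3 in THF/iPrOH gives the N-phenyl enamine F9. Aqueous HCl hydrolyses it to the deoxybenzoin, and the fallback comes back at 8.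

**Further compounds**

F1 | step 6 | 3-hydroxy-4,5-dimethoxybenzaldehyde | COc1cc(C=O)cc(O)c1OC
F2 | step 6 | 5-ethenyl-2,3-dimethoxyphenol | COc1cc(C=C)cc(O)c1OC
F3 | step 6 | 9-[2-(3-{[9-borabicyclo[3.3.1]nonan-9-yl]oxy}-4,5-dimethoxyphenyl)ethyl]-9-borabicyclo[3.3.1]nonane | COc1cc(CCB2C3CCCC2CCC3)cc(OB2C3CCCC2CCC3)c1OC
F4 | step 6 | 1-(4-fluorophenyl)-2-(2-{3-[2-(3-hydroxy-4,5-dimethoxyphenyl)ethyl]phenoxy}-3-methoxyphenyl)ethan-1-one | COc1cc(CCc2cccc(Oc3c(OC)cccc3CC(=O)c3ccc(F)cc3)c2)cc(O)c1OC
F5 | step 6 | tri-O-methyl ether of 18 (macrocyclic trimethyl ether ketone) | COc1cc2cc(c1OC)Oc1ccc(cc1)C(=O)Cc1cccc(OC)c1Oc1cccc(c1)CC2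
F6 | step 7 | tris(tert-butyldimethylsilyl) ether of 18 | CC(C)(C)[Si](C)(C)Oc1cc2cc(c1O[Si](C)(C)C(C)(C)C)Oc1ccc(cc1)C(=O)Cc1cccc(O[Si](C)(C)C(C)(C)C)c1Oc1cccc(c1)CC2
F7 | step 7 | tris(tert-butyldimethylsilyl) ether of 19, (S)-alcohol | CC(C)(C)[Si](C)(C)Oc1cc2cc(c1O[Si](C)(C)C(C)(C)C)Oc1ccc(cc1)[C@@H](O)Cc1cccc(O[Si](C)(C)C(C)(C)C)c1Oc1cccc(c1)CC2
F8 | step 2 | diphenyl [anilino(4-fluorophenyl)methyl]phosphonate (racemic) | O=P(Oc1ccccc1)(Oc1ccccc1)C(Nc1ccccc1)c1ccc(F)cc1
F9 | step 2 | N-{2-[2-(3-bromophenoxy)-3-methoxyphenyl]-1-(4-fluorophenyl)ethenyl}aniline (E/Z mixture) | COc1cccc(C=C(Nc2ccccc2)c2ccc(F)cc2)c1Oc1cccc(Br)c1
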